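**Retrosynthetic overview**
Target 23 ⇐ Teuber oxidation of ring B at C5′ ⇐ resorcinol 22 ⇐ bis-MOM isoflavan 21 ⇐ stereoretentive protodeboronation of the C3 boronate 20.
Key disconnection C2–C3 (ring C, the pyran): 20 ⇐ acyclic carbamate 17 by lithiation at C3, capture by the O1–CH2–B(pin) arm to a seven-membered boronate ring (C3–B–C2–O1–C8a–C4a–C4), then 1,2-shift of C2 from B to C3 with loss of the carbamate; the C–B bonds are temporary and are cut in step 13.
Enabling feature: O1 is the phenol oxygen of ring A, so C2 can be carried as an aryloxymethyl boronate; C3 is benzylic to ring B and four bonds from O1 (O1–C8a–C4a–C4–C3), so a C3 carbinol can become a configurationally stable lithiated carbamate that reaches the boron.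
17 ⇐ (S)-alcohol 14 (asymmetric transfer hydrogenation) ⇐ ketone 13 ⇐ palladium α-arylation (C4–C4a) of ring B methyl ketone 7 with ring A bromide 12; both prenyl groups come from directed ortho-metalation.
Ring order: rings A and B are bought (3,5-dimethoxyphenol, resorcinol); ring C is the only ring formed (step 12); the quinone of ring B is generated last (step 15).

Key step: step 12

Remark: C3 of the given structure is read as (R); prenyl = 3-methylbut-2-en-1-yl, MOM = methoxymethyl, TIPS = tri(propan-2-yl)silyl, pin = pinacolato, Cb = N,N-di(propan-2-yl)carbamoyl.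

**Route**

Step 1
Reactants: 1 resorcinol
Product: 2 1,3-bis(methoxymethoxy)benzene
Conditions: MOMCl, iPr2NEt, CH2Cl2, 0 °C → rt
Reagents that add atoms: chloromethyl methyl ether (MOMCl), COCCl
Why: Double O-alkylation of the phenols (Williamson-type acetal formation) protects ring B and installs the two groups that later direct ortho-lithiation.

Step 2
Reactants: 2 1,3-bis(methoxymethoxy)benzene
Product: 4 1,3-bis(methoxymethoxy)-2-prenylbenzene, via aryllithium 3 (not isolated)
Conditions: n-BuLi, THF, 0 °C → rt; then CuI (10 mol %), prenyl bromide, −78 °C → rt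
Reagents that add atoms: prenyl bromide (1-bromo-3-methylbut-2-ene), CC(C)=CCBr
Why: Directed ortho-metalation between the two cooperating OMOM groups, then CuI-catalysed allylic substitution, should give the linear prenyl arene (future C3′ prenyl).

Step 3
Reactants: 4 1,3-bis(methoxymethoxy)-2-prenylbenzene
Product: 7 1-[2,4-bis(methoxymethoxy)-3-prenylphenyl]ethan-1-one, via aryllithium 5 (not isolated), via lithium hemiaminal alkoxide 6 (not isolated)
Conditions: n-BuLi, TMEDA, THF, −20 → 0 °C; then MeC(O)N(OMe)Me, −78 °C → rt; H2O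
Reagents that add atoms: N-methoxy-N-methylacetamide, CC(=O)N(C)OC
Why: A second directed ortho-metalation at the only position ortho to an OMOM group, then Weinreb amide acylation (the chelated adduct 6 blocks over-addition), should give the ring B methyl ketone.

Step 4
Reactants: 8 3,5-dimethoxyphenol
Product: 9 (3,5-dimethoxyphenoxy)tri(propan-2-yl)silane
Conditions: TIPSCl, imidazole, DMF, rt
Reagents that add atoms: chlorotri(propan-2-yl)silane (TIPSCl), CC(C)[Si](Cl)(C(C)C)C(C)C
Why: Silylation of the phenol gives a bulky, poorly coordinating ether that shields its two neighbouring positions and later releases O1.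

Step 5
Reactants: 9 (3,5-dimethoxyphenoxy)tri(propan-2-yl)silane
Product: 11 [3,5-dimethoxy-4-prenylphenoxy]tri(propan-2-yl)silane, via aryllithium 10 (not isolated)
Conditions: n-BuLi, THF, 0 °C → rt; then CuI (10 mol %), prenyl bromide, −78 °C → rt
Reagents that add atoms: prenyl bromide (1-bromo-3-methylbut-2-ene), CC(C)=CCBr
Why: Directed ortho-metalation should go to the carbon between the two methoxy groups (the positions next to OTIPS are shielded), and CuI-catalysed prenylation then places the prenyl group at the future C6.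

Step 6
Reactants: 11 [3,5-dimethoxy-4-prenylphenoxy]tri(propan-2-yl)silane
Product: 12 [2-bromo-3,5-dimethoxy-4-prenylphenoxy]tri(propan-2-yl)silane
Conditions: NBS (1.0 equiv), CH2Cl2, −78 → −40 °C, dark
Reagents that add atoms: N-bromosuccinimide, O=C1CCC(=O)N1Br
Why: Electrophilic aromatic bromination at one of the two equivalent free ring positions, each activated by three oxygen donors, should outpace reaction at the trisubstituted prenyl alkene at low temperature.

Step 7
Reactants: 7 1-[2,4-bis(methoxymethoxy)-3-prenylphenyl]ethan-1-one; 12 [2-bromo-3,5-dimethoxy-4-prenylphenoxy]tri(propan-2-yl)silane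
Product: 13 1-[2,4-bis(methoxymethoxy)-3-prenylphenyl]-2-[2,4-dimethoxy-3-prenyl-6-(TIPS-oxy)phenyl]ethan-1-one
Conditions: Pd(OAc)2 (3 mol %), XPhos (6 mol %), K3PO4, toluene, 100 °C
Reagents that add atoms: none
Why: Palladium-catalysed α-arylation of the methyl ketone enolate with the aryl bromide forms the C4–C4a bond, and the di-ortho-substituted aryl group should prevent a second arylation.

Step 8
Reactants: 13 ketone
Product: 14 (1S)-1-[2,4-bis(methoxymethoxy)-3-prenylphenyl]-2-[2,4-dimethoxy-3-prenyl-6-(TIPS-oxy)phenyl]ethan-1-ol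
Conditions: RuCl[(S,S)-TsDPEN](p-cymene) (2 mol %), HCO2H/Et3N (5:2), DMF, 40 °C
Reagents that add atoms: none
Why: Noyori–Ikariya asymmetric transfer hydrogenation with the (S,S)-catalyst should deliver hydride to the aryl ketone face fixed by the CH/π contact with ring B, setting the (S)-carbinol at the future C3 (as for aryl methyl ketones) while leaving the prenyl alkenes untouched.

Step 9
Reactants: 14 (S)-alcohol
Product: 15 (1S)-1-[2,4-bis(methoxymethoxy)-3-prenylphenyl]-2-[2,4-dimethoxy-3-prenyl-6-(TIPS-oxy)phenyl]ethyl N,N-di(propan-2-yl)carbamate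
Conditions: iPr2NC(O)Cl, Et3N, DMAP (cat.), toluene, 90 °C
Reagents that add atoms: N,N-di(propan-2-yl)carbamoyl chloride, CC(C)N(C(C)C)C(Cl)=O
Why: O-carbamoylation (nucleophilic acyl substitution at oxygen, no change at the stereocentre) installs the group that directs lithiation and later leaves.

Step 10
Reactants: 15 TIPS-protected carbamate
Product: 16 (1S)-1-[2,4-bis(methoxymethoxy)-3-prenylphenyl]-2-[6-hydroxy-2,4-dimethoxy-3-prenylphenyl]ethyl N,N-di(propan-2-yl)carbamate
Conditions: TBAF, AcOH, THF, 0 °C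
Reagents that add atoms: none
Why: Buffered fluoride cleavage of the aryl silyl ether frees the ring A phenol (O1) without touching the MOM ethers or the carbamate.

Step 11
Reactants: 16 phenol carbamate
Product: 17 (1S)-1-[2,4-bis(methoxymethoxy)-3-prenylphenyl]-2-[2,4-dimethoxy-3-prenyl-6-{(pinacolboryl)methoxy}phenyl]ethyl N,N-di(propan-2-yl)carbamate
Conditions: ICH2Bpin, K2CO3, MeCN, 50 °C
Reagents that add atoms: 2-(iodomethyl)-4,4,5,5-tetramethyl-1,3,2-dioxaborolane, ICB1OC(C)(C)C(C)(C)O1
Why: Williamson etherification of the phenoxide with the α-iodo boronate (direct SN2 or boron-ate formation then 1,2-shift, same product) attaches C2 as an aryloxymethyl pinacol boronate.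

Step 12
Reactants: 17 boronate-tethered (S)-carbamate
Product: 20 2-{(3R)-3-[2,4-bis(methoxymethoxy)-3-prenylphenyl]-5,7-dimethoxy-6-prenyl-3,4-dihydro-2H-chromen-3-yl}-4,4,5,5-tetramethyl-1,3,2-dioxaborolane, via lithiated carbamate 18 (not isolated), via cyclic boronate complex 19 (not isolated)
Conditions: LiN(iPr)2 (1.3 equiv), Et2O/THF (5:1), −78 °C, 2 h; then −78 → 40 °C, 12 h
Reagents that add atoms: none
Why: Proposed new method: LiN(iPr)2, a base that does not add irreversibly to a pinacol boronate, removes the C3–H of 17 (dipole-stabilised by the carbamate C=O, benzylic to ring B) to give the configurationally stable lithiated carbamate 18, whose C–Li bond is captured with retention by the tethered boron (Li–O(pinacol) contact) to form the seven-membered cyclic boronate complex 19 (ring C3–B–C2–O1–C8a–C4a–C4); on warming, C2 migrates from boron to C3 anti to the leaving carbamate (1,2-metallate rearrangement, inversion at C3), which forms the C2–C3 bond and leaves boron outside the ring. The closest known reaction type is the stereospecific intermolecular lithiation–borylation of enantioenriched secondary benzylic carbamates with alkyl pinacol boronates; new here are the tethered boron, the amide base used with boron already present and the ring-contracting 1,2-shift. Ring C is closed by contraction of the seven-membered ate ring to the six-membered pyran (formally a 6-exo-tet displacement at C3 by C2), the C3–B–C2 bridge being a bond set that is absent from the target. The C3 stereocentre is not made here but transferred from the (S)-carbinol of step 8: retention in lithiation and borylation and inversion in the migration should give (R)-20 with boron in the place of the future hydrogen. The step needs C3–H deprotonation in preference to the benzylic and allylic CH2 groups and to attack at boron, which carbamate-directed deprotonation at −78 °C and the hindered amide should secure; it also needs loss of the carbamate and not of the ring A aryloxide from C2, which is expected because the carbamate is by far the better leaving group and C2 is the only carbon ligand on boron that can migrate.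

Step 13
Reactants: 20 tertiary boronic ester
Product: 21 (3R)-3-[2,4-bis(methoxymethoxy)-3-prenylphenyl]-5,7-dimethoxy-6-prenyl-3,4-dihydro-2H-chromene
Conditions: CsF (1.5 equiv), H2O (1.1 equiv), 1,4-dioxane, 45 °C
Reagents that add atoms: none
Why: Fluoride-promoted protodeboronation of a tertiary benzylic pinacol boronate should protonate C3 on the face of the C–B bond (retention), so the configuration transferred in step 12 becomes the (3R) C–H stereocentre.

Step 14
Reactants: 21 bis-MOM isoflavan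
Product: 22 4-[(3R)-5,7-dimethoxy-6-prenyl-3,4-dihydro-2H-chromen-3-yl]-2-prenylbenzene-1,3-diol
Conditions: 3 M aq. HCl, MeOH/THF, 25–40 °C
Reagents that add atoms: none
Why: Acid-catalysed acetal methanolysis removes both MOM groups, and the mild temperature should limit acid-induced cyclisation of the C3′ prenyl group onto the freed phenols.

Step 15
Reactants: 22 resorcinol isoflavan
Product: 23 2-hydroxy-5-[(3R)-5,7-dimethoxy-6-prenyl-3,4-dihydro-2H-chromen-3-yl]-3-prenylcyclohexa-2,5-diene-1,4-dione (target)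
Conditions: (KSO3)2NO (2.5 equiv), KH2PO4 buffer, acetone/H2O, 0 °C → rt
Reagents that add atoms: potassium nitrosodisulfonate (Fremy's salt), [K+].[K+].[O]N(S(=O)(=O)[O-])S(=O)(=O)[O-]
Why: Teuber oxidation should oxygenate ring B at C5′, the only free position para to the C2′ hydroxyl (and ortho to the C4′ hydroxyl), giving the 2-hydroxy-1,4-benzoquinone tautomer, while the ring A aryl ethers, both prenyl groups and C3 are untouched.

**Compound list**
1 | resorcinol (benzene-1,3-diol) | Oc1cccc(O)c1 | starting material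
2 | 1,3-bis(methoxymethoxy)benzene | COCOc1cccc(OCOC)c1 | intermediate
3 | 2,6-bis(methoxymethoxy)phenyllithium (not isolated) | COCOc1cccc(OCOC)c1[Li] | intermediate
4 | 1,3-bis(methoxymethoxy)-2-(3-methylbut-2-en-1-yl)benzene | COCOc1cccc(OCOC)c1CC=C(C)C | intermediate
5 | 2,4-bis(methoxymethoxy)-3-prenylphenyllithium (not isolated) | COCOc1ccc([Li])c(OCOC)c1CC=C(C)C | intermediate
6 | lithium 1-[2,4-bis(methoxymethoxy)-3-prenylphenyl]-1-[methoxy(methyl)amino]ethan-1-olate (not isolated) | COCOc1ccc(C(C)(O[Li])N(C)OC)c(OCOC)c1CC=C(C)C | intermediate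
7 | 1-[2,4-bis(methoxymethoxy)-3-(3-methylbut-2-en-1-yl)phenyl]ethan-1-one | COCOc1ccc(C(C)=O)c(OCOC)c1CC=C(C)C | intermediate
8 | 3,5-dimethoxyphenol | COc1cc(O)cc(OC)c1 | starting material
9 | (3,5-dimethoxyphenoxy)tri(propan-2-yl)silane | COc1cc(OC)cc(O[Si](C(C)C)(C(C)C)C(C)C)c1 | intermediate
10 | 2,6-dimethoxy-4-(TIPS-oxy)phenyllithium (not isolated) | COc1cc(O[Si](C(C)C)(C(C)C)C(C)C)cc(OC)c1[Li] | intermediate
11 | [3,5-dimethoxy-4-(3-methylbut-2-en-1-yl)phenoxy]tri(propan-2-yl)silane | COc1cc(O[Si](C(C)C)(C(C)C)C(C)C)cc(OC)c1CC=C(C)C | intermediate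
12 | [2-bromo-3,5-dimethoxy-4-(3-methylbut-2-en-1-yl)phenoxy]tri(propan-2-yl)silane | COc1cc(O[Si](C(C)C)(C(C)C)C(C)C)c(Br)c(OC)c1CC=C(C)C | intermediate
13 | 1-[2,4-bis(methoxymethoxy)-3-prenylphenyl]-2-[2,4-dimethoxy-3-prenyl-6-{[tri(propan-2-yl)silyl]oxy}phenyl]ethan-1-one | COCOc1ccc(C(=O)Cc2c(OC)c(CC=C(C)C)c(OC)cc2O[Si](C(C)C)(C(C)C)C(C)C)c(OCOC)c1CC=C(C)C | intermediate
14 | (1S)-1-[2,4-bis(methoxymethoxy)-3-prenylphenyl]-2-[2,4-dimethoxy-3-prenyl-6-{[tri(propan-2-yl)silyl]oxy}phenyl]ethan-1-ol | COCOc1ccc([C@@H](O)Cc2c(OC)c(CC=C(C)C)c(OC)cc2O[Si](C(C)C)(C(C)C)C(C)C)c(OCOC)c1CC=C(C)C | intermediate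
15 | (1S)-1-[2,4-bis(methoxymethoxy)-3-prenylphenyl]-2-[2,4-dimethoxy-3-prenyl-6-{[tri(propan-2-yl)silyl]oxy}phenyl]ethyl N,N-di(propan-2-yl)carbamate | COCOc1ccc([C@@H](OC(=O)N(C(C)C)C(C)C)Cc2c(OC)c(CC=C(C)C)c(OC)cc2O[Si](C(C)C)(C(C)C)C(C)C)c(OCOC)c1CC=C(C)C | intermediate
16 | (1S)-1-[2,4-bis(methoxymethoxy)-3-prenylphenyl]-2-[6-hydroxy-2,4-dimethoxy-3-prenylphenyl]ethyl N,N-di(propan-2-yl)carbamate | COCOc1ccc([C@@H](OC(=O)N(C(C)C)C(C)C)Cc2c(OC)c(CC=C(C)C)c(OC)cc2O)c(OCOC)c1CC=C(C)C | intermediate
17 | (1S)-1-[2,4-bis(methoxymethoxy)-3-prenylphenyl]-2-[2,4-dimethoxy-3-prenyl-6-[(4,4,5,5-tetramethyl-1,3,2-dioxaborolan-2-yl)methoxy]phenyl]ethyl N,N-di(propan-2-yl)carbamate | COCOc1ccc([C@@H](OC(=O)N(C(C)C)C(C)C)Cc2c(OC)c(CC=C(C)C)c(OC)cc2OCB3OC(C)(C)C(C)(C)O3)c(OCOC)c1CC=C(C)C | intermediate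
18 | (S)-C3-lithiated carbamate of 17 (lithium in the place of the carbinol hydrogen; not isolated) | COCOc1ccc([C@@]([Li])(OC(=O)N(C(C)C)C(C)C)Cc2c(OC)c(CC=C(C)C)c(OC)cc2OCB3OC(C)(C)C(C)(C)O3)c(OCOC)c1CC=C(C)C | intermediate
19 | lithium salt of the seven-membered cyclic boronate complex (spiro pinacol borate; boron bonded to C3 and C2, carbamate still on C3; not isolated) | COCOc1ccc([C@@]2(OC(=O)N(C(C)C)C(C)C)Cc3c(OC)c(CC=C(C)C)c(OC)cc3OC[B-]24OC(C)(C)C(C)(C)O4)c(OCOC)c1CC=C(C)C.[Li+] | intermediate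
20 | 2-{(3R)-3-[2,4-bis(methoxymethoxy)-3-prenylphenyl]-5,7-dimethoxy-6-prenyl-3,4-dihydro-2H-chromen-3-yl}-4,4,5,5-tetramethyl-1,3,2-dioxaborolane | COc1cc2c(c(OC)c1CC=C(C)C)C[C@](B3OC(C)(C)C(C)(C)O3)(c1ccc(OCOC)c(CC=C(C)C)c1OCOC)CO2 | intermediate
21 | (3R)-3-[2,4-bis(methoxymethoxy)-3-prenylphenyl]-5,7-dimethoxy-6-prenyl-3,4-dihydro-2H-chromene | COc1cc2c(c(OC)c1CC=C(C)C)C[C@H](c1ccc(OCOC)c(CC=C(C)C)c1OCOC)CO2 | intermediate
22 | 4-[(3R)-5,7-dimethoxy-6-prenyl-3,4-dihydro-2H-chromen-3-yl]-2-prenylbenzene-1,3-diol | COc1cc2c(c(OC)c1CC=C(C)C)C[C@H](c1ccc(O)c(CC=C(C)C)c1O)CO2 | intermediate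
23 | 2-hydroxy-5-[(3R)-5,7-dimethoxy-6-(3-methylbut-2-en-1-yl)-3,4-dihydro-2H-chromen-3-yl]-3-(3-methylbut-2-en-1-yl)cyclohexa-2,5-diene-1,4-dione | COc1cc2c(c(OC)c1CC=C(C)C)C[C@H](C1=CC(=O)C(O)=C(CC=C(C)C)C1=O)CO2 | target

**Step count and risks**
Total step count: 15. Longest linear sequence: 12 steps (8 → 23 through steps 4–15; the ring B branch 1 → 7 → 23 is equally 12).

Steps most likely to fail:

1. Step 12 (Proposed new method). The amide base may fail to deprotonate C3–H of the electron-rich benzylic carbamate while boron is present. The tethered boron may attack the carbanion on the face opposite to lithium, which would erode or reverse the configuration. The ate complex may also open by loss of the ring A aryloxide instead of contracting. Fallback, using known intermolecular lithiation–borylation and closing ring C at O1–C2 instead; it sets out from 15 and returns at 21. Carbamate 15 is lithiated with s-BuLi/TMEDA in Et2O at −78 °C (no boron present) to the lithiated carbamate F1. Addition of 2-{[(4-methoxyphenyl)methoxy]methyl}-4,4,5,5-tetramethyl-1,3,2-dioxaborolane gives the boronate complex F2, which rearranges on warming to the acyclic tertiary boronic ester F3. CsF/H2O protodeboronation (retention; the β-alkoxide is a poor leaving group) gives the PMB ether F4. DDQ in CH2Cl2/pH 7 buffer gives the primary alcohol F5, and MsCl/Et3N gives the mesylate F6. TBAF then cleaves the silyl ether, and the phenoxide closes ring C by intramolecular Williamson etherification to give 21.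

2. Step 13. After fluoride activation the C3–B bond can align anti to the C2–O1 bond, so β-elimination with opening of ring C may outrun protonation. The electron-rich ring B also slows protonation, with a risk of partial loss of configuration. Fallback without any C3–B bond; it sets out from 13 and returns at 21. Ketone 13 undergoes Wittig methylenation (Ph3PCH3Br, KOtBu, THF) to the 1,1-disubstituted alkene F7. Enantioselective anti-Markovnikov hydroboration with HBpin follows, using a chiral iminopyridine–oxazoline CoCl2 complex activated by NaBHEt3 or CuCl with a chiral bisphosphine. The ligand enantiomer is chosen for the (R) product, and the prenyl alkenes are inert; this gives the primary boronate F8. TBAF gives the phenol F9, and NaBO3 oxidation gives the diol F10. Mitsunobu etherification (PPh3, DIAD) closes ring C to 21.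

3. Step 7. Oxidative addition and C–C reductive elimination at the di-ortho-substituted, electron-rich aryl bromide next to the bulky silyl ether may be slow, so hydrodebromination and catalyst decomposition could take over. Fallback by polar C–C bond formation without palladium; it sets out from 12 and returns at 13. Bromide 12 undergoes bromine–lithium exchange (t-BuLi, THF, −78 °C) to the aryllithium F11. Opening of ethylene oxide (BF3·OEt2) gives the arylethanol F12, and Dess–Martin oxidation gives the arylacetaldehyde F13. Addition of aryllithium 5 (made from 4 as in step 3) gives the racemic alcohol F14, and a second Dess–Martin oxidation returns ketone 13.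

Further compounds
F1 | step 12 | (S)-C3-lithiated carbamate of 15 | COCOc1ccc([C@@]([Li])(OC(=O)N(C(C)C)C(C)C)Cc2c(OC)c(CC=C(C)C)c(OC)cc2O[Si](C(C)C)(C(C)C)C(C)C)c(OCOC)c1CC=C(C)C
F2 | step 12 | lithium salt of the acyclic boronate complex (boron bonded to C3, to CH2OPMB and to pinacol) | COCOc1ccc([C@@]([B-]3(COCc4ccc(OC)cc4)OC(C)(C)C(C)(C)O3)(OC(=O)N(C(C)C)C(C)C)Cc2c(OC)c(CC=C(C)C)c(OC)cc2O[Si](C(C)C)(C(C)C)C(C)C)c(OCOC)c1CC=C(C)C.[Li+]
F3 | step 12 | 2-[(2R)-2-[2,4-bis(methoxymethoxy)-3-prenylphenyl]-1-[2,4-dimethoxy-3-prenyl-6-(TIPS-oxy)phenyl]-3-[(4-methoxyphenyl)methoxy]propan-2-yl]-4,4,5,5-tetramethyl-1,3,2-dioxaborolane | COCOc1ccc([C@](B3OC(C)(C)C(C)(C)O3)(COCc3ccc(OC)cc3)Cc2c(OC)c(CC=C(C)C)c(OC)cc2O[Si](C(C)C)(C(C)C)C(C)C)c(OCOC)c1CC=C(C)C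
F4 | step 12 | (2R)-2-[2,4-bis(methoxymethoxy)-3-prenylphenyl]-3-[2,4-dimethoxy-3-prenyl-6-(TIPS-oxy)phenyl]propyl 4-methoxybenzyl ether | COCOc1ccc([C@H](COCc3ccc(OC)cc3)Cc2c(OC)c(CC=C(C)C)c(OC)cc2O[Si](C(C)C)(C(C)C)C(C)C)c(OCOC)c1CC=C(C)C
F5 | step 12 | (2R)-2-[2,4-bis(methoxymethoxy)-3-prenylphenyl]-3-[2,4-dimethoxy-3-prenyl-6-(TIPS-oxy)phenyl]propan-1-ol | COCOc1ccc([C@H](CO)Cc2c(OC)c(CC=C(C)C)c(OC)cc2O[Si](C(C)C)(C(C)C)C(C)C)c(OCOC)c1CC=C(C)C
F6 | step 12 | (2R)-2-[2,4-bis(methoxymethoxy)-3-prenylphenyl]-3-[2,4-dimethoxy-3-prenyl-6-(TIPS-oxy)phenyl]propyl methanesulfonate | COCOc1ccc([C@H](COS(C)(=O)=O)Cc2c(OC)c(CC=C(C)C)c(OC)cc2O[Si](C(C)C)(C(C)C)C(C)C)c(OCOC)c1CC=C(C)C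
F7 | step 13 | 2-[2,4-bis(methoxymethoxy)-3-prenylphenyl]-3-[2,4-dimethoxy-3-prenyl-6-(TIPS-oxy)phenyl]prop-1-ene | COCOc1ccc(C(=C)Cc2c(OC)c(CC=C(C)C)c(OC)cc2O[Si](C(C)C)(C(C)C)C(C)C)c(OCOC)c1CC=C(C)C
F8 | step 13 | 2-[(2R)-2-[2,4-bis(methoxymethoxy)-3-prenylphenyl]-3-[2,4-dimethoxy-3-prenyl-6-(TIPS-oxy)phenyl]propyl]-4,4,5,5-tetramethyl-1,3,2-dioxaborolane | COCOc1ccc([C@H](CB3OC(C)(C)C(C)(C)O3)Cc2c(OC)c(CC=C(C)C)c(OC)cc2O[Si](C(C)C)(C(C)C)C(C)C)c(OCOC)c1CC=C(C)C
F9 | step 13 | 2-[(2R)-2-[2,4-bis(methoxymethoxy)-3-prenylphenyl]-3-(pinacolboryl)propyl]-3,5-dimethoxy-4-prenylphenol | COCOc1ccc([C@H](CB3OC(C)(C)C(C)(C)O3)Cc2c(OC)c(CC=C(C)C)c(OC)cc2O)c(OCOC)c1CC=C(C)C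
F10 | step 13 | 2-[(2R)-2-[2,4-bis(methoxymethoxy)-3-prenylphenyl]-3-hydroxypropyl]-3,5-dimethoxy-4-prenylphenol | COCOc1ccc([C@H](CO)Cc2c(OC)c(CC=C(C)C)c(OC)cc2O)c(OCOC)c1CC=C(C)C
F11 | step 7 | 2,4-dimethoxy-3-prenyl-6-(TIPS-oxy)phenyllithium | [Li]c1c(OC)c(CC=C(C)C)c(OC)cc1O[Si](C(C)C)(C(C)C)C(C)C
F12 | step 7 | 2-[2,4-dimethoxy-3-prenyl-6-(TIPS-oxy)phenyl]ethan-1-ol | OCCc1c(OC)c(CC=C(C)C)c(OC)cc1O[Si](C(C)C)(C(C)C)C(C)C
F13 | step 7 | 2-[2,4-dimethoxy-3-prenyl-6-(TIPS-oxy)phenyl]acetaldehyde | O=CCc1c(OC)c(CC=C(C)C)c(OC)cc1O[Si](C(C)C)(C(C)C)C(C)C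
F14 | step 7 | racemic 1-[2,4-bis(methoxymethoxy)-3-prenylphenyl]-2-[2,4-dimethoxy-3-prenyl-6-(TIPS-oxy)phenyl]ethan-1-ol | COCOc1ccc(C(O)Cc2c(OC)c(CC=C(C)C)c(OC)cc2O[Si](C(C)C)(C(C)C)C(C)C)c(OCOC)c1CC=C(C)C
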